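At early times the theta run already falls short. At 15.0 s, the gap between the charge and the sum of the readings is 44.7% of the Z lost. At 90.0 s it is still 48.2%, so I treat the gap as a sink that doesn't feed on.

| setting | theta | alpha | south-west | north-east |
|---|---|---|---|---|
| Z | 0.40 M | 0.29 M | 0.59 M | 0.59 M |
| J | 1.18 M | 1.18 M | 1.20 M | 1.80 M |
| remark | run made earlier | run made earlier |  |  |
| time |  |  | 8.0 min | 8.0 min |

| run | time / s | Z / % | L / % | Q / % | X / % | E / % |
|---|---|---|---|---|---|---|
| theta | 15.0 | 62 | 2 | 7 | 11 | 1 |
| theta | 30.0 | 41 | 3 | 7 | 7 | 1 |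
| theta | 50.0 | 24 | 3 | 11 | 12 | 7 |
| theta | 60.0 | 26 | 2 | 11 | 9 | 5 |
| theta | 80.0 | 13 | 5 | 12 | 11 | 5 |
| theta | 90.0 | 15 | 3 | 20 | 13 | 8 |
| alpha | 10.0 | 72 | 4 | 0 | 7 | 1 |
| alpha | 12.0 | 68 | 0 | 2 | 8 | 3 |
| alpha | 20.0 | 54 | 3 | 7 | 9 | 2 |
| alpha | 40.0 | 34 | 4 | 8 | 12 | 0 |
| alpha | 60.0 | 25 | 7 | 14 | 17 | 4 |
| alpha | 90.0 | 18 | 6 | 19 | 13 | 2 |

(scatter of a reading: 2 percentage points)

- which of these there is most of at the end, counted by the Z in it, south-west (L / X / Q / E)
- which of these there is most of at the end, counted by the Z in it, north-east (L / X / Q / E)
- amount of the one of these that there is most of at the end, in percent of the Z charged, south-west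
- amount of the one of these that there is most of at the end, in percent of the Z charged, north-east

- in percentages every species weighs as the Z in it: one E counts as two

Between those theta readings [Z] gives a half-life of 36.6 s. I take it for both new flasks, so 8.0 min is 13.1 half-lives, far longer, and the end amount is set by what Z turns into.

My measure is the yield on conversion: Q at the last theta reading divided by the Z lost by then, 23.5%. That is the lower edge of my estimate, for X and L staying put, and it carries the scatter of the readings; alpha gives 23.2%. The upper edge lets Q take up L and X too, which gives 42.4%. J was the same in both runs, so the bracket is untested for north-east, and both new flasks hold more Z than either run. I commit to Q in both flasks, inside that bracket.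

The forecast also says Q for south-west and Q for north-east, but at 55% and 60%, above my bracket. It reads the gap differently, as “probably a reservoir that feeds on to products”.

South-west gives Q at 21.5%, north-east Q at 26.6%.

    Z + X → E (k = 0.0274 /M/s)
    X ⇌ Q (K = 2.30, k = 0.0404 /s)
    Z + J → X + D (k = 0.0102 /M/s)
    X ⇌ L (K = 0.453, k = 0.0654 /s)
    2 Z → G (k = 0.0355 /M/s)

Left until 80.0 min, south-west holds Q at 21.5%. South-west's Q lies 2.0 percentage points under my measure, the lower edge, against a scatter of 2 points; north-east's Q is more than that edge and less than the upper one.

Now take south-west stopped at 3.0 min. That is 4.92 half-lives, which leaves Z at 3.31%, and my measure then gives Q 22.7%. The flask has Z 2.90% and Q 19.8%.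

Readings and results were generated by integration for substances that don't exist; noise was put on by code.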